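Locants (briarane type): C1 ring-fusion C(CH3), C2 CH(OAc), C3/C4 CH2, C5(CH3)=C6, C7 lactone OCH, C8 C(OH), C9 CH(OH), C10 ring-fusion CH (these ten form the large ring). C11 is C(CH3)(CHO), C12 CHO, C13 CH2, C14 CH(OAc), C17 lactone CH(CH3), and C15/C20 are the methyls on C1/C11.
Enabling feature: the triad C14(O)-C1(quaternary, CH3)-C2(O) straddles the fusion bond C1-C10 of the cyclopentane and the ten-membered ring, and it is the retron of an epoxy-alcohol semipinacol shift. Cutting C1-C10 and rejoining C10 to C14 turns the 5/10 bicycle into a cyclobutanol fused to an eleven-membered ring (C14, C1-C10) that carries a C1-C2 epoxide.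
Further cuts: C1=C2 (ring-closing metathesis), C8-C17 plus the ester bond (bromopropionate, Reformatsky lactone annulation), C6-C7 (Nozaki-Hiyama-Kishi coupling), C14-O (ene oxygenation), C10-C11 and C13-C14 (intramolecular keteniminium [2+2] across an O9-C12 tether).
Forward order of rings: oxolane and cyclobutanone together, then the eleven-membered ring, then the γ-lactone. The key shift then gives the cyclopentanone and the ten-membered ring, and the O9-C12 ring is opened last to CHO and C9-OH.
Stereochemistry: C9 and a relay centre at C8 come from 2-deoxy-L-ribose, C10/C11 from the tethered [2+2], and the C14 carbinol from a convex-face ene reaction. C7 is set by Felkin-Anh addition, C8/C17 by the lactone tether, C1/C2 by Z olefin, directed epoxidation and stereospecific shift, and C14-H by chelate-controlled hydride.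

Key step: step 22

Remark: the hydroxy aldehyde 38 and its O9-C12 lactol are tautomers, and the open form drawn in the target is taken as the resting form.
Remark: the temporary acetal carbon C12 (14-37) is drawn as the exo anomer. The CHBr centre of 27-30 is left undefined because the acyl bromide is racemic. Both centres are erased later.
TBS = tert-butyldimethylsilyl.

Step 1
Reactants: 1 2-deoxy-L-ribose
Product: 2 2-deoxy-L-ribono-1,4-lactone [(4R,5S)-4-hydroxy-5-(hydroxymethyl)oxolan-2-one]
Conditions: Br2, H2O, rt
Reagents that add atoms: none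
Why: Bromine-water oxidation of the aldose hemiacetal (classical aldonolactone formation) gives the γ-lactone and leaves the two carbinol centres of the sugar, the future C9 and the relay centre C8, untouched.

Step 2
Reactants: 2 2-deoxy-L-ribono-1,4-lactone
Product: 3 5-O-TBS lactone
Conditions: TBSCl, imidazole, DMF, 0 °C
Reagents that add atoms: tert-butyldimethylsilyl chloride CC(C)(C)[Si](C)(C)Cl
Why: Silyl ether protection is selective for the unhindered primary hydroxyl (future O7) over the ring secondary one.

Step 3
Reactants: 3 5-O-TBS lactone; 4 3-bromo-2-methylprop-1-ene (methallyl bromide)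
Product: 5 3-O-methallyl-5-O-TBS lactone
Conditions: Ag2O, 4 Å sieves, DMF, rt, dark
Reagents that add atoms: none
Why: Silver-oxide-mediated Williamson etherification works without free alkoxide, which avoids β-elimination of the β-oxy lactone, and hangs the alkene partner C13=C11(C20)-C12 on O9.

Step 4
Reactants: 5 3-O-methallyl-5-O-TBS lactone
Product: 6 hydroxy amide 1-[(3R,4S)-5-(TBSO)-4-hydroxy-3-(2-methylallyloxy)pentanoyl]pyrrolidine
Conditions: pyrrolidine, THF, 40 °C
Reagents that add atoms: pyrrolidine C1CCNC1
Why: Aminolysis of the γ-lactone by the strongly nucleophilic secondary amine gives the tertiary amide required for keteniminium formation and frees O8 without touching a stereocentre.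

Step 5
Reactants: 6 hydroxy amide
Product: 7 bis-silyl amide 1-[(3R,4S)-4,5-bis(TBSO)-3-(2-methylallyloxy)pentanoyl]pyrrolidine
Conditions: TBSOTf, 2,6-lutidine, CH2Cl2, -78 to 0 °C
Reagents that add atoms: tert-butyldimethylsilyl triflate CC(C)(C)[Si](C)(C)OS(=O)(=O)C(F)(F)F
Why: Silylation with the silyl triflate protects the hindered secondary O8 so that nothing nucleophilic or acidic remains for the amide activation.

Step 6
Reactants: 7 bis-silyl amide
Product: 10 cyclobutanone (1S,4R,5R)-4-[(1S)-1,2-bis(TBSO)ethyl]-1-methyl-3-oxabicyclo[3.2.0]heptan-6-one (cis-fused; side chain exo), via keteniminium triflate 8 (not isolated), via cyclobutaniminium triflate 9 (not isolated)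
Conditions: Tf2O, 2,4,6-collidine, ClCH2CH2Cl, 0 °C to reflux; then H2O, reflux
Reagents that add atoms: water O
Why: O-Triflation of the amide and loss of the α-proton give keteniminium ion 8, whose intramolecular [2+2] cycloaddition to the 1,1-disubstituted alkene (then hydrolysis of iminium 9) is well known for three-atom tethers: the electrophilic C14 bonds to the CH2 terminus C13 because positive charge builds up at tertiary C11, the tether enforces the cis ring fusion that places C12 and C9 on one face (C10 and C11 set), and the C9 side chain takes the exo position so that C9 dictates the absolute sense.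

Step 7
Reactants: 10 cyclobutanone
Product: 11 keto lactone (1S,4R,5R)-4-[(1S)-1,2-bis(TBSO)ethyl]-1-methyl-3-oxabicyclo[3.2.0]heptane-2,6-dione
Conditions: RuCl3 (cat.), NaIO4, CCl4/MeCN/H2O, rt
Reagents that add atoms: sodium periodate [Na+].[O-]I(=O)(=O)=O
Why: RuO4-catalysed oxidation of a cyclic ether to the lactone attacks the only OCH2 group of the oxolane (C12), raising it towards the aldehyde level before any alkene is present, while silyl ethers and the ketone are inert.

Step 8
Reactants: 11 keto lactone; 12 isopropyltriphenylphosphonium iodide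
Product: 13 isopropylidene lactone (C14=C1 alkylidenecyclobutane; C1 bears C15 and a second methyl)
Conditions: n-BuLi, THF, 0 °C; then 11, -78 °C to rt
Reagents that add atoms: none
Why: Wittig olefination takes place at the strained and highly electrophilic cyclobutanone in preference to the neopentyl lactone carbonyl and creates no stereocentre.

Step 9
Reactants: 13 isopropylidene lactone
Product: 14 lactol (C12 hemiacetal)
Conditions: i-Bu2AlH, CH2Cl2, -78 °C
Reagents that add atoms: none
Why: Low-temperature hydride reduction of a γ-lactone stops at the aluminium hemiacetal and gives the lactol, which puts C12 at the aldehyde oxidation level.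

Step 10
Reactants: 14 lactol
Product: 15 methyl acetal (C12-OMe; O9 in the ring)
Conditions: MeOH, PPTS (cat.), CH2Cl2, 0 °C to rt
Reagents that add atoms: methanol CO
Why: Acid-catalysed acetalisation of the lactol through the cyclic oxocarbenium ion masks the C12 aldehyde and O9 together as a mixed methyl acetal that is orthogonal to fluoride; the anomeric centre is temporary.

Step 11
Reactants: 15 methyl acetal
Product: 17 tertiary allylic alcohol (C14-OH exo and syn to H10 and C20; isopropenyl endo and syn to C9 and C12), via allylic hydroperoxide 16 (not isolated)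
Conditions: O2, tetraphenylporphyrin, hν, CH2Cl2, -20 °C; then PPh3
Reagents that add atoms: dioxygen O=O
Why: Schenck ene reaction of singlet oxygen with the tetrasubstituted alkene: oxygen adds to C14 from the convex face of the bicycle (the side of H10 and C20) and a methyl hydrogen is abstracted because abstraction of a ring hydrogen would give a cyclobutene, so that after phosphine reduction the C14 hydroxyl is exo and the isopropenyl group sits endo, cis to C9 and C12, an arrangement that direct convex-face addition of an alkenyl metal to ketone 11 would not give.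

Step 12
Reactants: 17 tertiary allylic alcohol
Product: 18 primary alcohol (O7-H free; O8 still TBS)
Conditions: HF·pyridine, pyridine, THF, 0 °C
Reagents that add atoms: none
Why: Buffered fluoride cleaves the primary silyl ether faster than the hindered secondary one (selective desilylation), and the medium is too weakly acidic to disturb the acetal or the vinylcyclobutanol.

Step 13
Reactants: 18 primary alcohol
Product: 19 α-silyloxy aldehyde (C7 = CHO)
Conditions: Dess-Martin periodinane, CH2Cl2, 0 °C to rt
Reagents that add atoms: none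
Why: Dess-Martin oxidation turns the primary alcohol into the aldehyde under near-neutral conditions without epimerising C8; the tertiary alcohol cannot react.

Step 14
Reactants: 20 but-3-enylmagnesium bromide; 21 propyne
Product: 24 (Z)-1-iodo-2-methylhexa-1,5-diene, via but-3-enylcopper 22 (not isolated), via alkenylcopper 23 (not isolated)
Conditions: CuBr·SMe2, Et2O/Me2S, -45 °C; propyne, -25 °C; I2, THF, -78 to 0 °C
Reagents that add atoms: iodine II
Why: syn-Carbocupration of propyne puts the butenyl group on the internal carbon cis to copper, and iodinolysis with retention gives the Z iodide that carries the C5=C6 geometry of the target.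

Step 15
Reactants: 19 α-silyloxy aldehyde; 24 (Z)-1-iodo-2-methylhexa-1,5-diene
Product: 25 C7 allylic alcohol (open triene; 7,8-anti)
Conditions: CrCl2, NiCl2 (cat.), DMSO, rt
Reagents that add atoms: none
Why: Nozaki-Hiyama-Kishi coupling: the alkenylchromium species forms with retention of the Z geometry, tolerates the free tertiary alcohol and the acetal, and adds to the α-silyloxy aldehyde in the Felkin-Anh sense, which sets C7 anti to the relay centre C8.

Step 16
Reactants: 25 C7 allylic alcohol
Product: 26 cis-fused bicyclo[9.2.0] diene diol (eleven-membered ring C14-C1=C2-C3-C4-C5=C6-C7-C8-C9-C10; both olefins Z)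
Conditions: second-generation Hoveyda-Grubbs catalyst, toluene (high dilution), 80 °C, argon sparge
Reagents that add atoms: none
Why: Ring-closing metathesis starts at the monosubstituted C2 vinyl group and closes on the isopropenyl group next to the free allylic hydroxyl, the trisubstituted C5=C6 olefin being inert; under reversible conditions the Z olefin should prevail because an E C1=C2 bond would force the short C3-C8 bridge, which already holds a Z olefin, into a nearly fully stretched shape.

Step 17
Reactants: 26 bicyclic diene diol; 27 2-bromopropanoyl bromide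
Product: 28 C7 2-bromopropanoate
Conditions: pyridine, CH2Cl2, -30 °C
Reagents that add atoms: none
Why: Esterification by the acid bromide is selective for the secondary allylic C7 hydroxyl over the tertiary C14 hydroxyl; the CHBr centre is lost in step 20.

Step 18
Reactants: 28 C7 2-bromopropanoate
Product: 29 C8 alcohol
Conditions: HF·pyridine, MeCN/THF, 0 °C to rt
Reagents that add atoms: none
Why: Fluoride-mediated desilylation under slightly acidic conditions frees O8 without acyl migration from O7 or attack on the α-bromo ester.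

Step 19
Reactants: 29 C8 alcohol
Product: 30 C8 ketone (α-acyloxy ketone)
Conditions: Dess-Martin periodinane, CH2Cl2, 0 °C
Reagents that add atoms: none
Why: Dess-Martin oxidation erases the relay centre and gives the C8 ketone under non-basic conditions that spare the acidic C7-H and the β,γ-olefin.

Step 20
Reactants: 30 C8 ketone
Product: 32 β-hydroxy-γ-lactone fused trans to the eleven-membered ring, via samarium enolate 31 (not isolated)
Conditions: SmI2 (2.2 equiv), THF, -78 °C; aq. NH4Cl
Reagents that add atoms: none
Why: Samarium-diiodide Reformatsky reaction: fast two-electron reduction of the C-Br bond gives the trivalent samarium enolate 31, which adds intramolecularly (5-exo-trig) to the C8 ketone from the face on which O7 stands while C6 eclipses the carbonyl, so that C9 and C6 end trans on the lactone and the C8 hydroxyl cis to C6; the C17 methyl takes the position trans to the bulky C9 branch, which is also the thermodynamic one at this epimerisable centre.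

Step 21
Reactants: 32 β-hydroxy-γ-lactone
Product: 33 C1-C2 epoxy cyclobutanol
Conditions: VO(acac)2 (cat.), t-BuOOH, CH2Cl2, 0 °C
Reagents that add atoms: tert-butyl hydroperoxide CC(C)(C)OO
Why: Hydroxyl-directed vanadium-catalysed epoxidation: with the small C14 hydroxyl eclipsing the Z olefin to relieve allylic strain against C3, C10 stands on the inner face and the vanadium-bound peroxide reaches only the outer face, which sets C1 and C2, while the C5=C6 olefin is deactivated by the allylic lactone oxygen and is merely homoallylic to the hindered C8 hydroxyl.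

Step 22
Reactants: 33 C1-C2 epoxy cyclobutanol
Product: 34 β-hydroxy ketone (C14 cyclopentanone trans-fused to the ten-membered ring; C1 quaternary; C2-OH)
Conditions: ZnBr2 (0.2 equiv), CH2Cl2, -20 °C to rt
Reagents that add atoms: none
Why: ZnBr2 binds the C14 hydroxyl and the epoxide oxygen, the tertiary C1-O bond ionises and the antiperiplanar cyclobutane bond C14-C10 shifts to C1 while C14-O becomes the carbonyl, a concerted semipinacol rearrangement. The closest known reaction type is the Lewis-acid rearrangement of 2,3-epoxy alcohols to β-hydroxy ketones, in particular the expansion of 1-(oxiranyl)cyclobutanols to 2-(1-hydroxyalkyl)cyclopentanones, which is driven by release of cyclobutane strain. Since C14, C1 and C10 all lie in the eleven-membered ring, the new C1-C10 bond expels C14 from it: one suprafacial 1,2-alkyl shift closes the ten-membered carbocycle C1-C10 (ring contraction by one atom) and the cyclopentanone C1-C10-C11-C13-C14 (ring expansion by one atom). C1 is formed with inversion at the epoxide carbon and C2 keeps its C-O bond, so both follow from the Z olefin and the epoxide face of step 21, C10 migrates with retention, and because C2 lies on the hydroxyl side of the C14-C1-C10 plane in the cis-fused bicycle it ends anti to C9, which gives the trans ring fusion with C15 syn to C12. The step needs migration of C10 and not of C13, and rearrangement ahead of transannular attack by the C5=C6 olefin or ionisation of the acetal. In the conformer of least strain (C3 next to the small hydroxyl) only C14-C10 is antiperiplanar to C1-O and C10 is the more substituted terminus, the backside of C1 is thereby shielded from the olefin, which is also deactivated by the allylic lactone oxygen, and a mild zinc halide at low temperature leaves the acetal and the tertiary C8 alcohol alone.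

Step 23
Reactants: 34 β-hydroxy ketone
Product: 36 C2,C14 syn-1,3-diol, via diethylborinate 35 (not isolated)
Conditions: Et2BOMe, THF/MeOH, -78 °C; NaBH4; then repeated evaporation from MeOH
Reagents that add atoms: none
Why: Narasaka-Prasad reduction: the boron chelate between O2 and the C14 carbonyl covers the face that carries C2, external borohydride attacks from the face of C15 and gives the 1,3-syn diol, that is the C14 configuration of the target; the lactone is inert at this temperature.

Step 24
Reactants: 36 syn-1,3-diol
Product: 37 C2,C14 diacetate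
Conditions: Ac2O, DMAP, pyridine, rt
Reagents that add atoms: acetic anhydride CC(=O)OC(C)=O
Why: DMAP-catalysed acetylation esterifies the two secondary alcohols whereas the tertiary C8 hydroxyl is too hindered and O9 is still locked in the acetal.

Step 25
Reactants: 37 diacetate
Product: 38 CNP0123121.2 (target)
Conditions: 1 M HCl, THF, rt
Reagents that add atoms: water O
Why: Mild acid hydrolysis of the mixed acetal releases the C12 aldehyde and the C9 hydroxyl in one operation and leaves acetates, lactone, tertiary alcohol and olefin untouched.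

Compound list
1 | 2-deoxy-L-ribose | O=CC[C@@H](O)[C@@H](O)CO | starting material
2 | 2-deoxy-L-ribono-1,4-lactone | O=C1C[C@@H](O)[C@H](CO)O1 | intermediate
3 | 5-O-TBS lactone | O=C1C[C@@H](O)[C@H](CO[Si](C)(C)C(C)(C)C)O1 | intermediate
4 | 3-bromo-2-methylprop-1-ene | C=C(C)CBr | starting material
5 | 3-O-methallyl-5-O-TBS lactone | O=C1C[C@@H](OCC(C)=C)[C@H](CO[Si](C)(C)C(C)(C)C)O1 | intermediate
6 | hydroxy amide | O=C(C[C@@H](OCC(C)=C)[C@@H](O)CO[Si](C)(C)C(C)(C)C)N1CCCC1 | intermediate
7 | bis-silyl amide | O=C(C[C@@H](OCC(C)=C)[C@@H](O[Si](C)(C)C(C)(C)C)CO[Si](C)(C)C(C)(C)C)N1CCCC1 | intermediate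
8 | keteniminium triflate | [O-]S(=O)(=O)C(F)(F)F.C1CC[N+](C1)=C=C[C@@H](OCC(C)=C)[C@@H](O[Si](C)(C)C(C)(C)C)CO[Si](C)(C)C(C)(C)C | intermediate
9 | cyclobutaniminium triflate | [O-]S(=O)(=O)C(F)(F)F.C1CC[N+](C1)=C2C[C@](C)(CO3)[C@@H]2[C@@H]3[C@@H](O[Si](C)(C)C(C)(C)C)CO[Si](C)(C)C(C)(C)C | intermediate
10 | cyclobutanone (3-oxabicyclo[3.2.0]heptan-6-one) | O=C1C[C@](C)(CO2)[C@@H]1[C@@H]2[C@@H](O[Si](C)(C)C(C)(C)C)CO[Si](C)(C)C(C)(C)C | intermediate
11 | keto lactone | O=C1C[C@](C)(C(=O)O2)[C@@H]1[C@@H]2[C@@H](O[Si](C)(C)C(C)(C)C)CO[Si](C)(C)C(C)(C)C | intermediate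
12 | isopropyltriphenylphosphonium iodide | CC(C)[P+](c1ccccc1)(c1ccccc1)c1ccccc1.[I-] | starting material
13 | isopropylidene lactone | CC(C)=C1C[C@](C)(C(=O)O2)[C@@H]1[C@@H]2[C@@H](O[Si](C)(C)C(C)(C)C)CO[Si](C)(C)C(C)(C)C | intermediate
14 | lactol | CC(C)=C1C[C@](C)([C@@H](O)O2)[C@@H]1[C@@H]2[C@@H](O[Si](C)(C)C(C)(C)C)CO[Si](C)(C)C(C)(C)C | intermediate
15 | methyl acetal | CC(C)=C1C[C@](C)([C@@H](OC)O2)[C@@H]1[C@@H]2[C@@H](O[Si](C)(C)C(C)(C)C)CO[Si](C)(C)C(C)(C)C | intermediate
16 | allylic hydroperoxide | OO[C@@]1(C(C)=C)C[C@](C)([C@@H](OC)O2)[C@@H]1[C@@H]2[C@@H](O[Si](C)(C)C(C)(C)C)CO[Si](C)(C)C(C)(C)C | intermediate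
17 | tertiary allylic alcohol (isopropenylcyclobutanol) | O[C@@]1(C(C)=C)C[C@](C)([C@@H](OC)O2)[C@@H]1[C@@H]2[C@@H](O[Si](C)(C)C(C)(C)C)CO[Si](C)(C)C(C)(C)C | intermediate
18 | primary alcohol | O[C@@]1(C(C)=C)C[C@](C)([C@@H](OC)O2)[C@@H]1[C@@H]2[C@@H](O[Si](C)(C)C(C)(C)C)CO | intermediate
19 | α-silyloxy aldehyde | O[C@@]1(C(C)=C)C[C@](C)([C@@H](OC)O2)[C@@H]1[C@@H]2[C@@H](O[Si](C)(C)C(C)(C)C)C=O | intermediate
20 | but-3-enylmagnesium bromide | C=CCC[Mg]Br | starting material
21 | propyne | CC#C | starting material
22 | but-3-enylcopper | [Cu]CCC=C | intermediate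
23 | (Z)-2-methylhexa-1,5-dienylcopper | [Cu]/C=C(/C)CCC=C | intermediate
24 | (Z)-1-iodo-2-methylhexa-1,5-diene | I/C=C(/C)CCC=C | intermediate
25 | C7 allylic alcohol (open triene) | O[C@@]1(C(C)=C)C[C@](C)([C@@H](OC)O2)[C@@H]1[C@@H]2[C@@H](O[Si](C)(C)C(C)(C)C)[C@H](/C=C(/C)CCC=C)O | intermediate
26 | cis-fused bicyclo[9.2.0] diene diol | O[C@@]12C[C@](C)([C@@H](OC)O3)[C@@H]1[C@@H]3[C@@H](O[Si](C)(C)C(C)(C)C)[C@H](/C=C(/C)CC/C=C2/C)O | intermediate
27 | 2-bromopropanoyl bromide | CC(Br)C(=O)Br | starting material
28 | C7 2-bromopropanoate | O[C@@]12C[C@](C)([C@@H](OC)O3)[C@@H]1[C@@H]3[C@@H](O[Si](C)(C)C(C)(C)C)[C@H](/C=C(/C)CC/C=C2/C)OC(=O)C(C)Br | intermediate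
29 | C8 alcohol | O[C@@]12C[C@](C)([C@@H](OC)O3)[C@@H]1[C@@H]3[C@@H](O)[C@H](/C=C(/C)CC/C=C2/C)OC(=O)C(C)Br | intermediate
30 | C8 ketone | O[C@@]12C[C@](C)([C@@H](OC)O3)[C@@H]1[C@@H]3C(=O)[C@H](/C=C(/C)CC/C=C2/C)OC(=O)C(C)Br | intermediate
31 | samarium enolate | O[C@@]12C[C@](C)([C@@H](OC)O3)[C@@H]1[C@@H]3C(=O)[C@H](/C=C(/C)CC/C=C2/C)O/C(O[Sm](I)I)=C/C | intermediate
32 | β-hydroxy-γ-lactone on the eleven-membered ring | O[C@@]12C[C@](C)([C@@H](OC)O3)[C@@H]1[C@@H]3[C@@]4(O)[C@H](/C=C(/C)CC/C=C2/C)OC(=O)[C@@H]4C | intermediate
33 | C1-C2 epoxy cyclobutanol | O[C@@]12C[C@](C)([C@@H](OC)O3)[C@@H]1[C@@H]3[C@@]4(O)[C@H](/C=C(/C)CC[C@H]5O[C@]52C)OC(=O)[C@@H]4C | intermediate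
34 | β-hydroxy ketone (5/10 skeleton) | O=C1C[C@](C)([C@@H](OC)O3)[C@@H]2[C@@H]3[C@@]4(O)[C@H](/C=C(/C)CC[C@@H](O)[C@@]12C)OC(=O)[C@@H]4C | intermediate
35 | O2 diethylborinate of 34 | O=C1C[C@](C)([C@@H](OC)O3)[C@@H]2[C@@H]3[C@@]4(O)[C@H](/C=C(/C)CC[C@@H](OB(CC)CC)[C@@]12C)OC(=O)[C@@H]4C | intermediate
36 | C2,C14 syn-diol | O[C@H]1C[C@](C)([C@@H](OC)O3)[C@@H]2[C@@H]3[C@@]4(O)[C@H](/C=C(/C)CC[C@@H](O)[C@@]12C)OC(=O)[C@@H]4C | intermediate
37 | C2,C14 diacetate | CC(=O)O[C@H]1C[C@](C)([C@@H](OC)O3)[C@@H]2[C@@H]3[C@@]4(O)[C@H](/C=C(/C)CC[C@@H](OC(C)=O)[C@@]12C)OC(=O)[C@@H]4C | intermediate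
38 | CNP0123121.2 | CC(=O)O[C@H]1C[C@](C)(C=O)[C@@H]2[C@@H](O)[C@@]3(O)[C@H](/C=C(/C)CC[C@@H](OC(C)=O)[C@@]12C)OC(=O)[C@@H]3C | target

Total step count: 25. Longest linear sequence: 24 (steps 1-13 and 15-25; step 14 is a one-step side branch).

Steps most likely to fail

Step 22 (semipinacol ring contraction).
- What may go wrong: the C13 methylene may migrate in place of C10, the C5=C6 olefin may capture the developing cation across the ring, or the Lewis acid may ionise the acetal.
- The fallback sets out from 33 and comes back at 34. It replaces the chelated hydroxy epoxide by an epoxy silyl ether, whose rearrangement needs a Lewis acid on the epoxide oxygen only.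
- TMSOTf and 2,6-lutidine (CH2Cl2, -78 °C) give the bis(trimethylsilyl) ether F9.
- The very bulky methylaluminium bis(4-bromo-2,6-di-tert-butylphenoxide) (CH2Cl2, -78 °C) cannot reach the acetal. It triggers the anti 1,2-shift with transfer of the silyl group from O14 to O2, which gives the β-silyloxy ketone F10 and also blocks retro-aldol cleavage.
- Aqueous citric acid in THF removes both silyl groups to give 34.

Step 16 (ring-closing metathesis).
- What may go wrong: the hindered endo isopropenyl group may fail to enter the metallacycle, oligomers may form, or the ring may close with E geometry.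
- The fallback sets out from 17 and comes back at 26. It makes C1=C2 by olefination and closes the ring at C6-C7.
- Ozonolysis of 17 (O3, CH2Cl2, -78 °C; Me2S) gives the α-hydroxy methyl ketone F1, which TMSOTf and 2,6-lutidine convert into the α-silyloxy ketone F2.
- In parallel, syn-carbocupration of propyne 21 with the copper reagent from ClMg(CH2)3OMgCl and CuBr·SMe2, then I2, gives (Z)-5-iodo-4-methylpent-4-en-1-ol F3.
- I2, PPh3 and imidazole give the diiodide F4, and PPh3 in refluxing MeCN gives the phosphonium iodide F5.
- The unstabilised ylide from F5 (NaN(SiMe3)2, THF, -78 °C) olefinates F2. α-Oxygenated methyl ketones are known to place the new chain cis to the oxygenated carbon, so the product is the Z,Z-dienyl iodide F6.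
- HF·pyridine removes the primary TBS and the trimethylsilyl group to give the diol F7, and Dess-Martin oxidation gives the aldehyde F8.
- An intramolecular Nozaki-Hiyama-Kishi reaction (CrCl2, NiCl2 cat., DMSO, high dilution) closes C6-C7 in the Felkin-Anh sense to give 26.

Step 6 (keteniminium [2+2]).
- What may go wrong: the activated amide may lose the β-methallyloxy group by elimination, or a silyl ether oxygen may intercept the keteniminium ion.
- The fallback sets out from 5 and comes back at 10. It uses the neutral ketene.
- LiOH (THF/H2O) opens 5 to the lithium hydroxy carboxylate F11, and TBSOTf with 2,6-lutidine gives the silyl ester silyl ether F12.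
- Oxalyl chloride with catalytic DMF converts the silyl ester directly into the acid chloride F13.
- Slow addition to Et3N in refluxing toluene generates the ketene F14, which undergoes the same tether-controlled intramolecular [2+2] cycloaddition to 10.

Further compounds
F1 | step 16 | α-hydroxy methyl ketone | O[C@@]1(C(C)=O)C[C@](C)([C@@H](OC)O2)[C@@H]1[C@@H]2[C@@H](O[Si](C)(C)C(C)(C)C)CO[Si](C)(C)C(C)(C)C
F2 | step 16 | α-trimethylsilyloxy methyl ketone | C[Si](C)(C)O[C@@]1(C(C)=O)C[C@](C)([C@@H](OC)O2)[C@@H]1[C@@H]2[C@@H](O[Si](C)(C)C(C)(C)C)CO[Si](C)(C)C(C)(C)C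
F3 | step 16 | (Z)-5-iodo-4-methylpent-4-en-1-ol | I/C=C(/C)CCCO
F4 | step 16 | (Z)-1,5-diiodo-2-methylpent-1-ene | I/C=C(/C)CCCI
F5 | step 16 | [(Z)-5-iodo-4-methylpent-4-enyl]triphenylphosphonium iodide | I/C=C(/C)CCC[P+](c1ccccc1)(c1ccccc1)c1ccccc1.[I-]
F6 | step 16 | Z,Z-dienyl iodide | C[Si](C)(C)O[C@@]1(/C(C)=C\CC/C(C)=C\I)C[C@](C)([C@@H](OC)O2)[C@@H]1[C@@H]2[C@@H](O[Si](C)(C)C(C)(C)C)CO[Si](C)(C)C(C)(C)C
F7 | step 16 | dienyl iodide diol | O[C@@]1(/C(C)=C\CC/C(C)=C\I)C[C@](C)([C@@H](OC)O2)[C@@H]1[C@@H]2[C@@H](O[Si](C)(C)C(C)(C)C)CO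
F8 | step 16 | dienyl iodide aldehyde | O[C@@]1(/C(C)=C\CC/C(C)=C\I)C[C@](C)([C@@H](OC)O2)[C@@H]1[C@@H]2[C@@H](O[Si](C)(C)C(C)(C)C)C=O
F9 | step 22 | bis(trimethylsilyl) ether of 33 | C[Si](C)(C)O[C@@]12C[C@](C)([C@@H](OC)O3)[C@@H]1[C@@H]3[C@@]4(O[Si](C)(C)C)[C@H](/C=C(/C)CC[C@H]5O[C@]52C)OC(=O)[C@@H]4C
F10 | step 22 | β-silyloxy ketone | O=C1C[C@](C)([C@@H](OC)O3)[C@@H]2[C@@H]3[C@@]4(O[Si](C)(C)C)[C@H](/C=C(/C)CC[C@@H](O[Si](C)(C)C)[C@@]12C)OC(=O)[C@@H]4C
F11 | step 6 | lithium hydroxy carboxylate | [Li+].[O-]C(=O)C[C@@H](OCC(C)=C)[C@@H](O)CO[Si](C)(C)C(C)(C)C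
F12 | step 6 | silyl ester silyl ether | CC(C)(C)[Si](C)(C)OC(=O)C[C@@H](OCC(C)=C)[C@@H](O[Si](C)(C)C(C)(C)C)CO[Si](C)(C)C(C)(C)C
F13 | step 6 | acid chloride | ClC(=O)C[C@@H](OCC(C)=C)[C@@H](O[Si](C)(C)C(C)(C)C)CO[Si](C)(C)C(C)(C)C
F14 | step 6 | ketene | O=C=C[C@@H](OCC(C)=C)[C@@H](O[Si](C)(C)C(C)(C)C)CO[Si](C)(C)C(C)(C)C
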